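**Plan**

- Retrosynthetic cuts, in order: (a) the lactone C12–O6, made last by oxidative lactonisation of a 2-methylene-1,4-diol; (b) C4–O and C2–C3 of the side chain, and O–C9, the latter delivered from the C2 carboxyl by iodolactonisation; (c) O–C1 and O–C5, by anti-dioxygenation of a C1=C5 alkene; (d) the ring bond C6–C7; (e) the cyclopropane bonds from crotonaldehyde and bromomalonate.
- Enabling feature: in the seven-membered carbocycle (C1, C5, C6, C7, C8, C9, C10) the bond C6–C7 lies opposite the methyl-bearing C10, whose two neighbours C1 and C9 are both oxygenated. A C1–C9 bond turns the ring into a cis-1,2-dialkenylcyclopropane (C1–C10–C9), whose [3,3] shift forms C6–C7 and leaves alkenes C1=C5 and C8=C9 where the oxygens are needed.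
- Forward order: cyclopropane (step 1); two E-alkenyl arms (steps 2–8); seven-membered ring (step 9); C1/C5 oxygens (steps 10–14); C5 ester and C9 oxygen through a bridged lactone (steps 15–19); side chain (steps 20–21); α-methylene lactone (steps 22–23).
- Stereochemistry: C10 from the organocatalytic cyclopropanation; C6 and C7 from the boat transition state of step 9 (E,E arms, methyl trans to both, hence C6/C7/C10 all cis); C1 and C5 from β-face epoxidation and Payne inversion at C1; C9 from the tethered iodolactonisation; C4 from catalyst-controlled conjugate borylation; the acyl centre from (S)-2-methylbutanoic acid.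

Key step: step 9

Remark (numbering): atoms are numbered as in a 4,5-seco-guaiane. The ring is C1, C5, C6, C7, C8, C9, C10; C2–C3–C4–C15 is the chain on C1, C14 the methyl on C10, C11–C13 the lactone carbons. α is the ring face of the C10 methyl, β the other. The target is 1α-OH, 5β-O-acyl, 6α-O, 7α-C11, 9β-OH, 10α-CH3, (4R).

Remark (assumption): the sense of induction of the chiral catalysts in steps 1 and 21 is taken from the usual steric models; if either proves reversed, the antipodal catalyst is used.

Step 1
Reactants: 1 (E)-but-2-enal; 2 dimethyl 2-bromomalonate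
Product: 3 dimethyl (2S,3S)-2-formyl-3-methylcyclopropane-1,1-dicarboxylate (formyl and methyl trans)
Conditions: (R)-α,α-diphenylprolinol trimethylsilyl ether (10 mol%), 2,6-lutidine (1.1 equiv), CH2Cl2, 0 °C
Reagents that add atoms: none
Why: Organocatalytic Michael-initiated ring closure (iminium-mediated malonate addition, then enamine C-alkylation with loss of bromide); the silyl ether shields one face of the iminium ion so that malonate should add to the Si face of the β-carbon, which sets C10, and ring closure places formyl trans to methyl.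

Step 2
Reactants: 3
Product: 5 methyl (1R,5S,6S)-6-methyl-2-oxo-3-oxabicyclo[3.1.0]hexane-1-carboxylate, via hydroxymethyl diester 4 (not isolated)
Conditions: NaBH4, MeOH, 0 °C; then TsOH·H2O (cat.), CH2Cl2, 25 °C
Reagents that add atoms: none
Why: Aldehyde-selective borohydride reduction followed by lactonisation, which can only use the ester cis to the new hydroxymethyl group and so tells the two malonate carbonyls apart (lactone carbonyl = future C5, free ester = future C2).

Step 3
Reactants: 5
Product: 6 methyl (1S,5S,6S)-2-hydroxy-6-methyl-3-oxabicyclo[3.1.0]hexane-1-carboxylate (lactol, both anomers)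
Conditions: i-Bu2AlH (1.05 equiv), CH2Cl2, −78 °C; Rochelle salt work-up
Reagents that add atoms: none
Why: Partial reduction of a γ-lactone to its lactol; the strained bicyclic lactone carbonyl should be more electrophilic than the acyclic methyl ester and the aluminate adduct is stable at −78 °C.

Step 4
Reactants: 6
Product: 7 methyl (1S,2S,3S)-1-ethynyl-2-(hydroxymethyl)-3-methylcyclopropane-1-carboxylate (ethynyl and CH2OH cis, methyl trans to both)
Conditions: dimethyl (1-diazo-2-oxopropyl)phosphonate (1.5 equiv), K2CO3 (2.5 equiv), MeOH, 0 to 25 °C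
Reagents that add atoms: dimethyl (1-diazo-2-oxopropyl)phosphonate, COP(=O)(OC)C(=[N+]=[N-])C(C)=O
Why: Seyferth–Gilbert homologation in its Ohira–Bestmann form acts on the open hydroxy-aldehyde tautomer of the lactol; the aldehyde sits on a quaternary carbon so nothing can epimerise, and the freed CH2OH is trans to the remaining ester and cannot relactonise.

Step 5
Reactants: 7
Product: 8 methyl (1S,2S,3S)-1-ethynyl-2-formyl-3-methylcyclopropane-1-carboxylate
Conditions: Dess–Martin periodinane (1.3 equiv), NaHCO3, CH2Cl2, 0 to 25 °C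
Reagents that add atoms: none
Why: Mild hypervalent-iodine oxidation of a primary alcohol under buffered conditions, which should leave the cis-configured cyclopropane carbaldehyde unepimerised.

Step 6
Reactants: 8
Product: 9 methyl (1S,2S,3S)-1-ethynyl-3-methyl-2-[(E)-2-(4,4,5,5-tetramethyl-1,3,2-dioxaborolan-2-yl)ethenyl]cyclopropane-1-carboxylate
Conditions: Cl2CHB(pin) (2 equiv), CrCl2 (8 equiv), LiI (4 equiv), THF, 25 °C
Reagents that add atoms: 2-(dichloromethyl)-4,4,5,5-tetramethyl-1,3,2-dioxaborolane, ClC(Cl)B1OC(C)(C)C(C)(C)O1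
Why: Takai–Utimoto boryl-olefination through a geminal dichromium species gives the E-alkenylboronate by anti elimination and tolerates the ester and the terminal alkyne; this step adds C7.

Step 7
Reactants: 10 2-bromoprop-2-en-1-ol
Product: 11 (2-bromoprop-2-enyloxy)triisopropylsilane
Conditions: i-Pr3SiCl (1.1 equiv), imidazole (2 equiv), DMF, 25 °C
Reagents that add atoms: chlorotriisopropylsilane, CC(C)[Si](Cl)(C(C)C)C(C)C
Why: Standard silylation of a primary allylic alcohol; the triisopropylsilyl group is chosen to survive the basic step 14.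

Step 8
Reactants: 9; 11
Product: 12 methyl (1S,2S,3S)-1-ethynyl-3-methyl-2-[(1E)-3-(triisopropylsilyloxymethyl)buta-1,3-dienyl]cyclopropane-1-carboxylate
Conditions: Pd(dppf)Cl2 (5 mol%), K3PO4 (3 equiv), THF/H2O 10:1, 50 °C
Reagents that add atoms: none
Why: Suzuki–Miyaura coupling of an alkenylboronate with an alkenyl bromide proceeds with retention at both alkenes and installs C11–C13 as a 1,1-disubstituted alkene that stays inert until step 23.

Step 9
Reactants: 12
Product: 14 methyl cycloheptadienecarboxylate with C1=C5 and C8=C9 double bonds, CO2Me on C1, 6α-pinacolboryl, 7α-[3-(triisopropylsilyloxy)prop-1-en-2-yl] and 10α-methyl (all three sp3 substituents cis), via cis-dialkenylcyclopropane 13 (not isolated)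
Conditions: pinacolborane (1.2 equiv), Cp2Zr(H)Cl (5 mol%), Et3N (10 mol%), toluene, 25 °C; then 70 °C
Reagents that add atoms: pinacolborane, B1OC(C)(C)C(C)(C)O1
Why: Catalytic syn-hydroboration of the terminal alkyne gives the E-alkenylboronate 13, a cis-1,2-dialkenylcyclopropane, which on warming undergoes a concerted [3,3]-sigmatropic shift in which the strained C1–C9 bond breaks as the alkene termini C6 and C7 bond. The closest known reaction type is the divinylcyclopropane–cycloheptadiene (Cope) rearrangement. The seven-membered ring closes by ring expansion through the boat transition state that the cis arrangement enforces, with both arms folded over the three-membered ring; C6–C7 is the only new σ bond and the new ring alkenes C1=C5 and C8=C9 are necessarily cis. C6 and C7 are controlled by the E geometry of the two arms, which places boron and the C11 unit cis to each other. Their relation to C10 is controlled by the cyclopropane: the methyl is trans to both arms, lies outside the fold of the boat and emerges cis to both new substituents, while C10 itself is untouched and carries over the absolute configuration of 3. The step needs alkyne-selective hydroboration beside a 1,3-diene and an ester (terminal alkynes react far faster under zirconium catalysis), the cis relation of the arms (fixed by lactone 5) and E,E geometry (steps 6, 8 and the syn H–B addition), so that rearrangement runs well below temperatures of cyclopropane stereomutation.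

Step 10
Reactants: 14
Product: 15 the 6α-hydroxy analogue of 14 (allylic alcohol, γ-hydroxy enoate)
Conditions: NaBO3·4H2O (3 equiv), THF/H2O 1:1, 25 °C
Reagents that add atoms: sodium perborate, [Na+].[O-]OB(O)O
Why: Oxidation of the allylic boronate by 1,2-migration from boron to oxygen occurs with retention and without allylic transposition, so the C6 oxygen keeps the α configuration set in step 9.

Step 11
Reactants: 15
Product: 16 the 6α-tert-butyldimethylsilyl ether of 15
Conditions: t-BuMe2SiOTf (1.3 equiv), 2,6-lutidine (2 equiv), CH2Cl2, −78 to 0 °C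
Reagents that add atoms: tert-butyldimethylsilyl triflate, CC(C)(C)[Si](C)(C)OS(=O)(=O)C(F)(F)F
Why: Silylation of the hindered secondary allylic alcohol removes the only hydroxyl that could direct the epoxidation of step 13 to the wrong face.

Step 12
Reactants: 16
Product: 17 allylic alcohol: as 16 but with CH2OH (C2) on C1 in place of CO2Me
Conditions: i-Bu2AlH (2.5 equiv), CH2Cl2, −78 °C
Reagents that add atoms: none
Why: 1,2-Reduction of the α,β-unsaturated methyl ester to the primary allylic alcohol, the silyl ethers and both other alkenes being inert.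

Step 13
Reactants: 17
Product: 18 1β,5β-epoxy alcohol (epoxide oxygen on the face opposite the C10 methyl and the C6 silyloxy group)
Conditions: VO(acac)2 (5 mol%), t-BuOOH (1.5 equiv, decane solution), CH2Cl2, 0 to 25 °C
Reagents that add atoms: tert-butyl hydroperoxide, CC(C)(C)OO
Why: Hydroxyl-directed vanadium-catalysed epoxidation touches only C1=C5, the one alkene allylic to a free hydroxyl; the exocyclic CH2OH can reach either face, so oxygen should enter from the β face, away from the α substituents on the flanking carbons C6 and C10 and from ring carbons C7 and C9, which lie below the alkene plane in the boat conformer.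

Step 14
Reactants: 18
Product: 20 triol: C1 carries CH2OH and a 1α-hydroxyl, 5β-hydroxyl, 6α-silyloxy, via spiro-epoxide 19 (not isolated)
Conditions: NaOH (0.5 M in H2O), t-BuOH, 70 °C
Reagents that add atoms: water (as hydroxide), O
Why: Payne rearrangement–opening: the C2 alkoxide displaces the epoxide oxygen at C1 with inversion, giving spiro-epoxide 19 with O1 on the α face and O5 left on the β face, and hydroxide then opens 19 at its unhindered CH2 terminus, so the tertiary hydroxyl ends cis to the C10 methyl and trans to O5.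

Step 15
Reactants: 20
Product: 21 α-hydroxy aldehyde (C2 = CHO), 1α-OH and 5β-OH free
Conditions: TEMPO (10 mol%), PhI(OAc)2 (1.2 equiv), CH2Cl2, 25 °C
Reagents that add atoms: none
Why: Oxoammonium-mediated oxidation is selective for the primary alcohol over the hindered secondary C5 hydroxyl and the tertiary one, and the aldehyde has no α-hydrogen to lose.

Step 16
Reactants: 21; 22 (S)-2-methylbutanoic acid
Product: 23 the 5β-[(S)-2-methylbutanoate] of 21
Conditions: DCC (1.5 equiv), DMAP (0.3 equiv), CH2Cl2, 0 to 25 °C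
Reagents that add atoms: none
Why: Steglich esterification acylates the only secondary hydroxyl (the tertiary C1 hydroxyl does not react) without inversion at C5 and with little risk to the α-centre of the acid.

Step 17
Reactants: 23
Product: 24 α-hydroxy acid (C2 = CO2H) carrying the C5 ester
Conditions: NaClO2 (3 equiv), NaH2PO4 (3 equiv), 2-methylbut-2-ene (10 equiv), t-BuOH/H2O, 0 to 25 °C
Reagents that add atoms: sodium chlorite, [Na+].[O-]Cl=O
Why: Pinnick oxidation converts the aldehyde to the acid under buffered conditions, with the alkene scavenger removing hypochlorite before it can reach C8=C9 or C11=C13.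

Step 18
Reactants: 24
Product: 25 bridged iodolactone: C2(=O)–O–C9 with the lactone oxygen 9β and iodine 8α
Conditions: I2 (3 equiv), NaHCO3 (5 equiv), MeCN, 0 °C, dark
Reagents that add atoms: iodine, II
Why: Kinetic iodolactonisation: the β-carboxylate on C1 attacks C9 in 5-exo mode anti to the iodonium ion, which fixes the C9 oxygen on the β face and puts iodine on C8; O5 is acylated, the silyl ether oxygens are poor nucleophiles, and C11=C13 has no internal nucleophile within reach.

Step 19
Reactants: 25
Product: 26 bridged lactone with C8 as CH2 (9β-O–C2 lactone, 1α-OH, 5β-ester)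
Conditions: Bu3SnH (1.5 equiv), AIBN (10 mol%), benzene, 80 °C
Reagents that add atoms: none
Why: Radical-chain dehalogenation; hydrogen transfer from the stannane to the C8 radical should be faster than any rearrangement, and no stereocentre is affected.

Step 20
Reactants: 26; 27 (E)-1-bromoprop-1-ene
Product: 28 (E)-but-2-enoyl ketone on C1 with free 9β-OH and 1α-OH (may equilibrate with its bridged hemiketal)
Conditions: 27 (2.6 equiv), t-BuLi (5.2 equiv), Et2O, −78 °C; then 26 in THF, −78 °C; AcOH quench at −78 °C
Reagents that add atoms: none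
Why: Single addition of an alkenyllithium to a lactone: the first equivalent forms the C1 alkoxide, whose chelation activates the adjacent lactone carbonyl over the hindered α-branched C5 ester, and the lactolate adduct survives until the cold quench, which releases the enone and the C9 hydroxyl.

Step 21
Reactants: 28
Product: 30 (4R)-β-hydroxy ketone (3-hydroxybutanoyl on C1), via β-boryl ketone 29 (not isolated)
Conditions: CuCl (5 mol%), NaOt-Bu (10 mol%), (R)-1-[(Sp)-2-(diphenylphosphino)ferrocenyl]ethyldicyclohexylphosphine (6 mol%), B2(pin)2 (1.1 equiv), MeOH (2 equiv), THF, 25 °C; then NaBO3·4H2O, THF/H2O, 25 °C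
Reagents that add atoms: sodium perborate, [Na+].[O-]OB(O)O (oxygen at C4); bis(pinacolato)diboron, CC1(C)OB(OC1(C)C)B1OC(C)(C)C(C)(C)O1 (boron of 29 only)
Why: Copper-boryl conjugate addition to the E-enone under ligand control places boron on the Re face of C4, and perborate oxidation with retention gives the (4R)-carbinol; the unactivated 1,1-disubstituted alkene and the free hydroxyls do not interfere.

Step 22
Reactants: 30
Product: 31 6α,12-diol (both silyl groups removed)
Conditions: HF·pyridine, pyridine, THF, 0 to 25 °C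
Reagents that add atoms: none
Why: Buffered acidic fluoride cleaves both silyl ethers without the base that would promote retro-aldol loss of C4 or migration of the C5 acyl group.

Step 23
Reactants: 31
Product: 34 the target, via enal 32 (not isolated), via lactol 33 (not isolated)
Conditions: MnO2 (activated, 30 equiv), CH2Cl2, 25 °C
Reagents that add atoms: none
Why: MnO2 oxidises only the primary allylic alcohol; the cis-disposed 6α-hydroxyl closes the five-membered lactol, which is oxidised in turn to the α-methylene-γ-butyrolactone, the ring fusion being cis because O6 and C11 were set cis in step 9.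

**Compound list**

1 | (E)-but-2-enal | C/C=C/C=O | starting material
2 | dimethyl 2-bromomalonate | COC(=O)C(Br)C(=O)OC | starting material
3 | dimethyl (2S,3S)-2-formyl-3-methylcyclopropane-1,1-dicarboxylate | C[C@H]1[C@H](C=O)C1(C(=O)OC)C(=O)OC | intermediate
4 | dimethyl (2S,3S)-2-(hydroxymethyl)-3-methylcyclopropane-1,1-dicarboxylate | C[C@H]1[C@H](CO)C1(C(=O)OC)C(=O)OC | intermediate
5 | methyl (1R,5S,6S)-6-methyl-2-oxo-3-oxabicyclo[3.1.0]hexane-1-carboxylate | C[C@H]1[C@@H]2COC(=O)[C@]12C(=O)OC | intermediate
6 | methyl (1S,5S,6S)-2-hydroxy-6-methyl-3-oxabicyclo[3.1.0]hexane-1-carboxylate (lactol) | C[C@H]1[C@@H]2COC(O)[C@]12C(=O)OC | intermediate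
7 | methyl (1S,2S,3S)-1-ethynyl-2-(hydroxymethyl)-3-methylcyclopropane-1-carboxylate | C[C@H]1[C@H](CO)[C@@]1(C#C)C(=O)OC | intermediate
8 | methyl (1S,2S,3S)-1-ethynyl-2-formyl-3-methylcyclopropane-1-carboxylate | C[C@H]1[C@H](C=O)[C@@]1(C#C)C(=O)OC | intermediate
9 | methyl (1S,2S,3S)-1-ethynyl-3-methyl-2-[(E)-2-(pinacolboryl)ethenyl]cyclopropane-1-carboxylate | C[C@H]1[C@H](/C=C/B2OC(C)(C)C(C)(C)O2)[C@@]1(C#C)C(=O)OC | intermediate
10 | 2-bromoprop-2-en-1-ol | OCC(Br)=C | starting material
11 | (2-bromoprop-2-enyloxy)triisopropylsilane | C=C(Br)CO[Si](C(C)C)(C(C)C)C(C)C | intermediate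
12 | methyl (1S,2S,3S)-1-ethynyl-3-methyl-2-[(1E)-3-(triisopropylsilyloxymethyl)buta-1,3-dienyl]cyclopropane-1-carboxylate | C[C@H]1[C@H](/C=C/C(=C)CO[Si](C(C)C)(C(C)C)C(C)C)[C@@]1(C#C)C(=O)OC | intermediate
13 | methyl (1S,2S,3S)-3-methyl-1-[(E)-2-(pinacolboryl)ethenyl]-2-[(1E)-3-(triisopropylsilyloxymethyl)buta-1,3-dienyl]cyclopropane-1-carboxylate (arms cis, methyl trans) | C[C@H]1[C@H](/C=C/C(=C)CO[Si](C(C)C)(C(C)C)C(C)C)[C@@]1(/C=C/B2OC(C)(C)C(C)(C)O2)C(=O)OC | intermediate
14 | cycloheptadiene ester: C1=C5 and C8=C9, CO2Me on C1, 6α-pinacolboryl, 7α-[3-(triisopropylsilyloxy)prop-1-en-2-yl], 10α-methyl | COC(=O)C1=C[C@H](B2OC(C)(C)C(C)(C)O2)[C@H](C(=C)CO[Si](C(C)C)(C(C)C)C(C)C)C=C[C@@H]1C | intermediate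
15 | 6α-hydroxy analogue of 14 | COC(=O)C1=C[C@H](O)[C@H](C(=C)CO[Si](C(C)C)(C(C)C)C(C)C)C=C[C@@H]1C | intermediate
16 | 6α-tert-butyldimethylsilyl ether of 15 | COC(=O)C1=C[C@H](O[Si](C)(C)C(C)(C)C)[C@H](C(=C)CO[Si](C(C)C)(C(C)C)C(C)C)C=C[C@@H]1C | intermediate
17 | allylic alcohol (CH2OH on C1), otherwise as 16 | OCC1=C[C@H](O[Si](C)(C)C(C)(C)C)[C@H](C(=C)CO[Si](C(C)C)(C(C)C)C(C)C)C=C[C@@H]1C | intermediate
18 | 1β,5β-epoxide of 17 | OC[C@]12O[C@H]1[C@H](O[Si](C)(C)C(C)(C)C)[C@H](C(=C)CO[Si](C(C)C)(C(C)C)C(C)C)C=C[C@@H]2C | intermediate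
19 | spiro-epoxide (C2H2–O–C1, oxygen α) with 5β-hydroxyl | C1O[C@@]12[C@@H](O)[C@H](O[Si](C)(C)C(C)(C)C)[C@H](C(=C)CO[Si](C(C)C)(C(C)C)C(C)C)C=C[C@@H]2C | intermediate
20 | triol: CH2OH and 1α-OH on C1, 5β-OH, 6α-silyloxy, C8=C9 | OC[C@@]1(O)[C@@H](O)[C@H](O[Si](C)(C)C(C)(C)C)[C@H](C(=C)CO[Si](C(C)C)(C(C)C)C(C)C)C=C[C@@H]1C | intermediate
21 | α-hydroxy aldehyde (CHO on C1), 5β-OH | O=C[C@@]1(O)[C@@H](O)[C@H](O[Si](C)(C)C(C)(C)C)[C@H](C(=C)CO[Si](C(C)C)(C(C)C)C(C)C)C=C[C@@H]1C | intermediate
22 | (S)-2-methylbutanoic acid | CC[C@H](C)C(=O)O | starting material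
23 | 5β-[(S)-2-methylbutanoate] of 21 | O=C[C@@]1(O)[C@@H](OC(=O)[C@@H](C)CC)[C@H](O[Si](C)(C)C(C)(C)C)[C@H](C(=C)CO[Si](C(C)C)(C(C)C)C(C)C)C=C[C@@H]1C | intermediate
24 | α-hydroxy acid (CO2H on C1) with the C5 ester | OC(=O)[C@@]1(O)[C@@H](OC(=O)[C@@H](C)CC)[C@H](O[Si](C)(C)C(C)(C)C)[C@H](C(=C)CO[Si](C(C)C)(C(C)C)C(C)C)C=C[C@@H]1C | intermediate
25 | bridged 8α-iodo-2,9β-lactone | O=C1O[C@@H]2[C@@H](I)[C@@H](C(=C)CO[Si](C(C)C)(C(C)C)C(C)C)[C@@H](O[Si](C)(C)C(C)(C)C)[C@H](OC(=O)[C@@H](C)CC)[C@@]1(O)[C@H]2C | intermediate
26 | bridged 2,9β-lactone (C8 = CH2) | O=C1O[C@@H]2C[C@@H](C(=C)CO[Si](C(C)C)(C(C)C)C(C)C)[C@@H](O[Si](C)(C)C(C)(C)C)[C@H](OC(=O)[C@@H](C)CC)[C@@]1(O)[C@H]2C | intermediate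
27 | (E)-1-bromoprop-1-ene | C/C=C/Br | starting material
28 | (E)-but-2-enoyl ketone with 9β-OH, 1α-OH, 5β-ester | C/C=C/C(=O)[C@@]1(O)[C@@H](OC(=O)[C@@H](C)CC)[C@H](O[Si](C)(C)C(C)(C)C)[C@H](C(=C)CO[Si](C(C)C)(C(C)C)C(C)C)C[C@@H](O)[C@@H]1C | intermediate
29 | (4R)-3-(pinacolboryl)butanoyl ketone | C[C@@H](B2OC(C)(C)C(C)(C)O2)CC(=O)[C@@]1(O)[C@@H](OC(=O)[C@@H](C)CC)[C@H](O[Si](C)(C)C(C)(C)C)[C@H](C(=C)CO[Si](C(C)C)(C(C)C)C(C)C)C[C@@H](O)[C@@H]1C | intermediate
30 | (4R)-3-hydroxybutanoyl ketone, bis-silyl ether | C[C@@H](O)CC(=O)[C@@]1(O)[C@@H](OC(=O)[C@@H](C)CC)[C@H](O[Si](C)(C)C(C)(C)C)[C@H](C(=C)CO[Si](C(C)C)(C(C)C)C(C)C)C[C@@H](O)[C@@H]1C | intermediate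
31 | 6α,12-diol (seco-lactone pentaol) | C[C@@H](O)CC(=O)[C@@]1(O)[C@@H](OC(=O)[C@@H](C)CC)[C@H](O)[C@H](C(=C)CO)C[C@@H](O)[C@@H]1C | intermediate
32 | C12 enal | C[C@@H](O)CC(=O)[C@@]1(O)[C@@H](OC(=O)[C@@H](C)CC)[C@H](O)[C@H](C(=C)C=O)C[C@@H](O)[C@@H]1C | intermediate
33 | C12 lactol | C=C1C(O)O[C@@H]2[C@H]1C[C@@H](O)[C@H](C)[C@@](O)(C(=O)C[C@@H](C)O)[C@H]2OC(=O)[C@@H](C)CC | intermediate
34 | CNP0291806.4 | C=C1C(=O)O[C@@H]2[C@H]1C[C@@H](O)[C@H](C)[C@@](O)(C(=O)C[C@@H](C)O)[C@H]2OC(=O)[C@@H](C)CC | target

**Step count and risks**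

Total steps: 23. Longest linear sequence: 22 (steps 1–6 and 8–23; step 7 is a one-step side branch).

Steps most likely to fail:

1. Step 14. The Payne equilibrium may stay on the side of 18, hydroxide may open 18 directly at C5, or the O6 silyl group may move to the O5 alkoxide at 70 °C. The fallback sets out from 18 and returns at 20. Phenyl isocyanate and pyridine convert 18 into the N-phenylcarbamate F1. BF3·OEt2 in Et2O at −20 °C, then dilute aqueous acid, should make the carbamate carbonyl oxygen open the epoxide at the adjacent tertiary C1 with inversion and hydrolyse the iminocarbonate to the 1α,2-cyclic carbonate F2 with the 5β-hydroxyl free. K2CO3 in MeOH then removes the carbonate to give 20.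

2. Step 20. The organolithium may also attack the C5 ester, the C1 alkoxide may take over the acyl group, or a second equivalent may add. The fallback sets out from 26 and returns at 28. The lactone is opened with the aluminium amide made from Me3Al and N,O-dimethylhydroxylamine hydrochloride (CH2Cl2, 0 °C) to the Weinreb amide F3. Its chelated adduct with (E)-prop-1-enyllithium (from 27, −78 °C) collapses only on work-up and gives 28.

3. Step 21. Facial selectivity at C4 may be eroded by the neighbouring C1 carbinol, or the enone may rest as its bridged hemiketal and react slowly. The fallback sets out from 26 and returns at 30. MeLi at −78 °C converts the lactone into the methyl ketone F4. A reagent-controlled boron aldol reaction (the enantiomer of diisopinocampheylboron chloride that gives the 4R product, Et3N, then acetaldehyde, oxidative work-up) forms C3–C4 and the C4 carbinol in one operation and gives 30.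

**Further compounds**

F1 | step 14 | N-phenylcarbamate of epoxy alcohol 18 | O=C(Nc1ccccc1)OC[C@]12O[C@H]1[C@H](O[Si](C)(C)C(C)(C)C)[C@H](C(=C)CO[Si](C(C)C)(C(C)C)C(C)C)C=C[C@@H]2C
F2 | step 14 | 1α,2-cyclic carbonate of triol 20 (5β-OH free) | O=C1OC[C@@]2(O1)[C@@H](O)[C@H](O[Si](C)(C)C(C)(C)C)[C@H](C(=C)CO[Si](C(C)C)(C(C)C)C(C)C)C=C[C@@H]2C
F3 | step 20 | N-methoxy-N-methylamide at C2 with free 9β-OH | CON(C)C(=O)[C@@]1(O)[C@@H](OC(=O)[C@@H](C)CC)[C@H](O[Si](C)(C)C(C)(C)C)[C@H](C(=C)CO[Si](C(C)C)(C(C)C)C(C)C)C[C@@H](O)[C@@H]1C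
F4 | step 21 | methyl ketone (acetyl on C1) with free 9β-OH | CC(=O)[C@@]1(O)[C@@H](OC(=O)[C@@H](C)CC)[C@H](O[Si](C)(C)C(C)(C)C)[C@H](C(=C)CO[Si](C(C)C)(C(C)C)C(C)C)C[C@@H](O)[C@@H]1C
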